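**Plan** (isochromene numbering: C1, O2, C3, C4, C4a, C5–C8, C8a)
- Retrosynthesis: cut the C7–O ester bond first (aroyl fluoride 25 plus tertiary alcohol 17), then O2–C3 of the pyran ring (back to an alkynol), then C4a–C4 and C8a–C1 together.
- Enabling feature: in the carbocyclic ring the ring-fusion carbons C4a and C8a are the β- and α-carbons of the C8 ketone, and each carries one exocyclic carbon (C4, C1). A cyclohexenone can therefore take the enyne at C4a and formaldehyde at C8a in one operation.
- Forward: carbocyclic enone 7 from (R)-carvone, three-component coupling, pyran ring by 6-endo-dig hydroalkoxylation, C4a=C8a reinstated with DDQ, diol unmasked, O6 silylated, O7 acylated, silyl groups removed.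
- Stereochemistry: C6 and C7 come from OsO4 addition anti to the carvone-derived acetoxy group, which is then eliminated. The C4a/C8a centres made in the coupling are transient. The E-propenyl geometry is brought in with the enyne.

Key step: step 5

Assumption: (E)-pent-3-en-1-yne (8) is taken as purchasable in geometrically pure form (otherwise the E isomer is obtained by fractional distillation), and monomeric formaldehyde (9) is generated by cracking paraformaldehyde just before use.

**Step 1**
Reactants: 1 (R)-carvone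
Product: 4 (5R)-5-acetoxy-2-methylcyclohex-2-en-1-one, via methoxy hydroperoxide 2 (not isolated), via peracetate 3 (not isolated)
Conditions: O3, MeOH–CH2Cl2, −78 °C, N2 purge; then Ac2O, Et3N, DMAP (cat.), CH2Cl2, 0 °C → rt
Reagents that add atoms: ozone, [O-][O+]=O; methanol, CO
Why: Ozone attacks the electron-rich 1,1-disubstituted alkene rather than the enone C=C, methanol traps the carbonyl oxide as 2, and acetylation triggers a Criegee rearrangement in which the ring carbon migrates to oxygen with retention, so C5 stays R and the acetyl carbons of 4 are the former isopropenyl carbons while acetic anhydride leaves as methyl acetate and acetic acid.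

**Step 2**
Reactants: 4 (5R)-5-acetoxy-2-methylcyclohex-2-en-1-one
Product: 5 (2R,3R,5R)-5-acetoxy-2,3-dihydroxy-2-methylcyclohexan-1-one
Conditions: OsO4 (cat.), NMO, citric acid, t-BuOH–H2O, rt
Reagents that add atoms: N-methylmorpholine N-oxide, C[N+]1([O-])CCOCC1; water, O (both oxygens are delivered through OsO4, O=[Os](=O)(=O)=O)
Why: Upjohn-type cis-dihydroxylation, helped by citric acid for this electron-poor trisubstituted alkene, should occur on the face opposite the C5 acetoxy group and so set the two carbinol centres (later C7 and C6) as R,R, and the minor syn diastereomer is removed here by chromatography because after step 4 it would become the enantiomer.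

**Step 3**
Reactants: 5 (2R,3R,5R)-5-acetoxy-2,3-dihydroxy-2-methylcyclohexan-1-one
Product: 6 (2R,3R,5R)-5-acetoxy-2,3-(isopropylidenedioxy)-2-methylcyclohexan-1-one
Conditions: Me2C(OMe)2, pyridinium p-toluenesulfonate (cat.), CH2Cl2, rt
Reagents that add atoms: 2,2-dimethoxypropane, COC(C)(C)OC
Why: Acid-catalysed transketalisation of the cis-diol gives the cis-fused dioxolane under conditions too mild to eliminate the β-acetoxy group, and no stereocentre is touched.

**Step 4**
Reactants: 6 (2R,3R,5R)-5-acetoxy-2,3-(isopropylidenedioxy)-2-methylcyclohexan-1-one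
Product: 7 (5R,6R)-5,6-(isopropylidenedioxy)-6-methylcyclohex-2-en-1-one
Conditions: DBU, CH2Cl2, 0 °C
Reagents that add atoms: none
Why: E1cB elimination in which DBU removes one of the only enolisable α-hydrogens and the β-acetoxy group departs, giving the conjugated enone and deleting the carvone-derived stereocentre once it has directed step 2.

**Step 5**
Reactants: 7 (5R,6R)-5,6-(isopropylidenedioxy)-6-methylcyclohex-2-en-1-one; 8 (E)-pent-3-en-1-yne; 9 formaldehyde
Product: 13 (2R,3R,5R,6R)-2-(hydroxymethyl)-5,6-(isopropylidenedioxy)-6-methyl-3-[(E)-pent-3-en-1-yn-1-yl]cyclohexan-1-one, via lithium acetylide 10 (not isolated), via alkynylalane 11 (not isolated), via aluminium enolate 12 (not isolated)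
Conditions: 8, n-BuLi, Et2O, −40 → 0 °C; Et2AlCl, 0 °C → rt; Ni(acac)2 (cat.), i-Bu2AlH (cat.), Et2O, 0 °C, then 7, −5 °C; CH2O (g), −78 → −20 °C; aq. KNaC4H4O6
Reagents that add atoms: none
Why: Low-valent nickel, generated from Ni(acac)2 and i-Bu2AlH, engages the enone, takes the alkynyl group from alane 11 by transmetalation and delivers it to C4a (forming C4a–C4), which leaves the diethylaluminium enolate 12 with its double bond fixed between C8 and C8a; this enolate then adds to monomeric formaldehyde (forming C8a–C1) and work-up frees aldol 13. The closest known reaction type is the nickel-catalysed conjugate addition of dialkylaluminium acetylides to s-trans cyclic enones, run in tandem with aldol trapping of the metal enolate as in three-component enone couplings. No ring is closed in this step. C4a is set by approach of the nickel–alkynyl species to the enone face opposite the C6–O bond of the cis-fused dioxolane, and C8a by formaldehyde adding to the enolate face opposite the new alkynyl group, giving the 4a,8a-trans product; both centres are removed again in step 7, so their level of control affects only handling. The step needs 1,4- over 1,2-addition, alkynyl over ethyl transfer and aldol reaction at C8a only: the nickel catalyst secures the first (the alane alone does not add in a conjugate sense to an enone that cannot become s-cis), the sp-carbon ligand transmetalates in preference to ethyl, and the enolate is formed regiospecifically and cannot equilibrate towards the quaternary C7.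

**Step 6**
Reactants: 13 (2R,3R,5R,6R)-2-(hydroxymethyl)-5,6-(isopropylidenedioxy)-6-methyl-3-[(E)-pent-3-en-1-yn-1-yl]cyclohexan-1-one
Product: 14 (4aS,6R,7R,8aR)-6,7-(isopropylidenedioxy)-7-methyl-3-[(E)-prop-1-en-1-yl]-4a,5,6,7-tetrahydro-1H-isochromen-8(8aH)-one
Conditions: Ph3PAuNTf2 (3 mol %), CH2Cl2, rt; filtration through Et3N-deactivated silica
Reagents that add atoms: none
Why: Monovalent gold activates the alkyne and the primary hydroxyl adds at the distal alkyne carbon C3 in a 6-endo-dig hydroalkoxylation, favoured over 5-exo-dig by the cation-stabilising propenyl group on C3 and by the trans ring fusion that a five-membered ring would strain, and protodeauration then gives the dienol ether without touching the four stereocentres.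

**Step 7**
Reactants: 14 (4aS,6R,7R,8aR)-6,7-(isopropylidenedioxy)-7-methyl-3-[(E)-prop-1-en-1-yl]-4a,5,6,7-tetrahydro-1H-isochromen-8(8aH)-one
Product: 15 (6R,7R)-6,7-(isopropylidenedioxy)-7-methyl-3-[(E)-prop-1-en-1-yl]-6,7-dihydro-1H-isochromen-8(5H)-one
Conditions: DDQ (1.1 equiv), CH2Cl2, 0 °C → rt
Reagents that add atoms: none
Why: DDQ dehydrogenation in which hydride is abstracted from C4a (allylic to the dienol ether, giving an oxygen-stabilised pentadienyl cation) and the acidic C8a proton is then lost, reinstating C4a=C8a in conjugation with both the ketone and the enol ether, with one equivalent at low temperature chosen to avoid further oxidation at C1.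

**Step 8**
Reactants: 15 (6R,7R)-6,7-(isopropylidenedioxy)-7-methyl-3-[(E)-prop-1-en-1-yl]-6,7-dihydro-1H-isochromen-8(5H)-one
Product: 16 (6R,7R)-6,7-dihydroxy-7-methyl-3-[(E)-prop-1-en-1-yl]-6,7-dihydro-1H-isochromen-8(5H)-one
Conditions: CF3CO2H–H2O (9:1), 0 °C, short contact; toluene azeotrope
Reagents that add atoms: none
Why: Acid-catalysed acetal hydrolysis, during which the ring enol ether, conjugated through C3=C4–C4a=C8a to the C8 carbonyl as a doubly vinylogous ester, should resist C-protonation for the short cold exposure that frees the diol with both configurations intact.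

**Step 9**
Reactants: 16 (6R,7R)-6,7-dihydroxy-7-methyl-3-[(E)-prop-1-en-1-yl]-6,7-dihydro-1H-isochromen-8(5H)-one
Product: 17 (6R,7R)-6-(tert-butyldimethylsilyloxy)-7-hydroxy-7-methyl-3-[(E)-prop-1-en-1-yl]-6,7-dihydro-1H-isochromen-8(5H)-one
Conditions: TBSOTf (1.1 equiv), 2,6-lutidine, CH2Cl2, −78 °C
Reagents that add atoms: tert-butyldimethylsilyl triflate, CC(C)(C)[Si](C)(C)OS(=O)(=O)C(F)(F)F
Why: Silyl triflate silylation at low temperature discriminates the secondary C6 hydroxyl from the tertiary C7 α-ketol hydroxyl on steric grounds.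

**Step 10**
Reactants: 18 methyl orsellinate
Product: 19 methyl 4-(benzyloxy)-2-hydroxy-6-methylbenzoate
Conditions: BnBr (1.05 equiv), K2CO3, acetone, reflux
Reagents that add atoms: benzyl bromide, BrCc1ccccc1
Why: Williamson etherification in which the 2-hydroxyl is tied up in a hydrogen bond to the ester carbonyl, so only the free and more acidic 4-hydroxyl is benzylated.

**Step 11**
Reactants: 19 methyl 4-(benzyloxy)-2-hydroxy-6-methylbenzoate
Product: 20 methyl 4-(benzyloxy)-2-methoxy-6-methylbenzoate
Conditions: MeI, K2CO3, DMF, rt → 40 °C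
Reagents that add atoms: iodomethane, CI
Why: Williamson methylation of the remaining chelated phenol, which proceeds in the more polar solvent DMF.

**Step 12**
Reactants: 20 methyl 4-(benzyloxy)-2-methoxy-6-methylbenzoate
Product: 21 4-(benzyloxy)-2-methoxy-6-methylbenzoic acid
Conditions: KOH, DMSO–H2O, 90 °C; then cold aq. HCl
Reagents that add atoms: potassium hydroxide (hydroxide oxygen of the new CO2H), [K+].[OH-]
Why: Saponification of the di-ortho-substituted ester needs forcing hydroxide in aqueous DMSO, the two ethers are inert, and cold acidification avoids protodecarboxylation of the electron-rich acid.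

**Step 13**
Reactants: 21 4-(benzyloxy)-2-methoxy-6-methylbenzoic acid
Product: 22 4-hydroxy-2-methoxy-6-methylbenzoic acid
Conditions: H2 (1 atm), 10% Pd/C, EtOAc–MeOH, rt
Reagents that add atoms: none
Why: Hydrogenolysis of the benzyl aryl ether over palladium on carbon, with nothing else in 21 reducible under these conditions.

**Step 14**
Reactants: 22 4-hydroxy-2-methoxy-6-methylbenzoic acid
Product: 24 2-methoxy-6-methyl-4-(triisopropylsilyloxy)benzoic acid, via bis-silyl compound 23 (not isolated)
Conditions: i-Pr3SiCl (2.3 equiv), imidazole, DMF, rt; then K2CO3, MeOH–THF–H2O, 0 °C → rt; cold aq. HCl to pH 4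
Reagents that add atoms: triisopropylsilyl chloride, CC(C)[Si](Cl)(C(C)C)C(C)C
Why: Silylation of both acidic hydroxyls followed by selective solvolysis of the far more labile silyl ester (carboxylate leaving group) leaves the robust aryl triisopropylsilyl ether.

**Step 15**
Reactants: 24 2-methoxy-6-methyl-4-(triisopropylsilyloxy)benzoic acid
Product: 25 2-methoxy-6-methyl-4-(triisopropylsilyloxy)benzoyl fluoride
Conditions: cyanuric fluoride, pyridine, CH2Cl2, −10 °C → rt
Reagents that add atoms: cyanuric fluoride, Fc1nc(F)nc(F)n1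
Why: Deoxyfluorination of the carboxylic acid with cyanuric fluoride gives the acyl fluoride, a compact and moisture-tolerant acyl donor suited to hindered couplings, without liberating free fluoride that could attack the silyl ether.

**Step 16**
Reactants: 17 (6R,7R)-6-(tert-butyldimethylsilyloxy)-7-hydroxy-7-methyl-3-[(E)-prop-1-en-1-yl]-6,7-dihydro-1H-isochromen-8(5H)-one; 25 2-methoxy-6-methyl-4-(triisopropylsilyloxy)benzoyl fluoride
Product: 27 (6R,7R)-6-(tert-butyldimethylsilyloxy)-7-methyl-8-oxo-3-[(E)-prop-1-en-1-yl]-5,6,7,8-tetrahydro-1H-isochromen-7-yl 2-methoxy-6-methyl-4-(triisopropylsilyloxy)benzoate, via lithium alkoxide 26 (not isolated)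
Conditions: LiN(SiMe3)2 (1.05 equiv), THF, −78 °C; then 25, −78 → 0 °C
Reagents that add atoms: none
Why: Alkoxide acylation by an acyl fluoride (addition–elimination) in which the lithium alkoxide of the only free hydroxyl attacks the compact C(=O)F group despite its two ortho substituents, while the lithium counter-ion, the low temperature and the bulky silyl group hold back 1,2-silyl migration, one equivalent of base avoids γ-deprotonation at C5, and C7 reacts at oxygen only so its configuration is retained.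

**Step 17**
Reactants: 27 (6R,7R)-6-(tert-butyldimethylsilyloxy)-7-methyl-8-oxo-3-[(E)-prop-1-en-1-yl]-5,6,7,8-tetrahydro-1H-isochromen-7-yl 2-methoxy-6-methyl-4-(triisopropylsilyloxy)benzoate
Product: 28 (6R,7R)-6-hydroxy-7-methyl-8-oxo-3-[(E)-prop-1-en-1-yl]-5,6,7,8-tetrahydro-1H-isochromen-7-yl 4-hydroxy-2-methoxy-6-methylbenzoate
Conditions: Bu4NF–AcOH (1:1, excess), THF, 0 °C → rt
Reagents that add atoms: none
Why: Fluoride-mediated cleavage of both Si–O bonds under acetic acid buffering, which avoids base-induced acyl migration from O7 to O6 (also disfavoured by the di-ortho-substituted aroyl group) and leaves the vinylogous ester and both stereocentres untouched.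

**Compound list**
1 | (R)-carvone, (5R)-2-methyl-5-(prop-1-en-2-yl)cyclohex-2-en-1-one | CC1=CC[C@H](CC1=O)C(C)=C | starting material
2 | (5R)-5-(1-hydroperoxy-1-methoxyethyl)-2-methylcyclohex-2-en-1-one (epimers at the peroxy carbon) | CC1=CC[C@H](CC1=O)C(C)(OC)OO | intermediate
3 | (5R)-5-[1-(acetylperoxy)-1-methoxyethyl]-2-methylcyclohex-2-en-1-one | CC1=CC[C@H](CC1=O)C(C)(OC)OOC(C)=O | intermediate
4 | (5R)-5-acetoxy-2-methylcyclohex-2-en-1-one | CC1=CC[C@H](CC1=O)OC(C)=O | intermediate
5 | (2R,3R,5R)-5-acetoxy-2,3-dihydroxy-2-methylcyclohexan-1-one (cis-diol trans to the acetoxy group) | O=C1[C@](C)(O)[C@H](O)C[C@@H](OC(C)=O)C1 | intermediate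
6 | (2R,3R,5R)-5-acetoxy-2,3-(isopropylidenedioxy)-2-methylcyclohexan-1-one | O=C1[C@]2(C)OC(C)(C)O[C@@H]2C[C@@H](OC(C)=O)C1 | intermediate
7 | (5R,6R)-5,6-(isopropylidenedioxy)-6-methylcyclohex-2-en-1-one | O=C1[C@]2(C)OC(C)(C)O[C@@H]2CC=C1 | intermediate
8 | (E)-pent-3-en-1-yne | C/C=C/C#C | starting material
9 | formaldehyde | C=O | starting material
10 | lithium (E)-pent-3-en-1-yn-1-ide | [Li]C#C/C=C/C | intermediate
11 | diethyl[(E)-pent-3-en-1-yn-1-yl]aluminium | CC[Al](CC)C#C/C=C/C | intermediate
12 | diethylaluminium C8=C8a enolate of (3R,5R,6R)-5,6-(isopropylidenedioxy)-6-methyl-3-[(E)-pent-3-en-1-yn-1-yl]cyclohexan-1-one | CC[Al](CC)OC1=C[C@H](C#C/C=C/C)C[C@H]2OC(C)(C)O[C@@]12C | intermediate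
13 | (2R,3R,5R,6R)-2-(hydroxymethyl)-5,6-(isopropylidenedioxy)-6-methyl-3-[(E)-pent-3-en-1-yn-1-yl]cyclohexan-1-one (alkynyl anti to the dioxolane oxygens, hydroxymethyl trans to alkynyl) | O=C1[C@]2(C)OC(C)(C)O[C@@H]2C[C@@H](C#C/C=C/C)[C@@H]1CO | intermediate
14 | (4aS,6R,7R,8aR)-6,7-(isopropylidenedioxy)-7-methyl-3-[(E)-prop-1-en-1-yl]-4a,5,6,7-tetrahydro-1H-isochromen-8(8aH)-one (trans ring fusion) | C/C=C/C1=C[C@@H]2C[C@H]3OC(C)(C)O[C@@]3(C)C(=O)[C@H]2CO1 | intermediate
15 | (6R,7R)-6,7-(isopropylidenedioxy)-7-methyl-3-[(E)-prop-1-en-1-yl]-6,7-dihydro-1H-isochromen-8(5H)-one | C/C=C/C1=CC2=C(CO1)C(=O)[C@]3(C)OC(C)(C)O[C@@H]3C2 | intermediate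
16 | (6R,7R)-6,7-dihydroxy-7-methyl-3-[(E)-prop-1-en-1-yl]-6,7-dihydro-1H-isochromen-8(5H)-one | C/C=C/C1=CC2=C(CO1)C(=O)[C@](C)(O)[C@H](O)C2 | intermediate
17 | (6R,7R)-6-(tert-butyldimethylsilyloxy)-7-hydroxy-7-methyl-3-[(E)-prop-1-en-1-yl]-6,7-dihydro-1H-isochromen-8(5H)-one | C/C=C/C1=CC2=C(CO1)C(=O)[C@](C)(O)[C@H](O[Si](C)(C)C(C)(C)C)C2 | intermediate
18 | methyl orsellinate (methyl 2,4-dihydroxy-6-methylbenzoate) | COC(=O)c1c(C)cc(O)cc1O | starting material
19 | methyl 4-(benzyloxy)-2-hydroxy-6-methylbenzoate | COC(=O)c1c(C)cc(OCc2ccccc2)cc1O | intermediate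
20 | methyl 4-(benzyloxy)-2-methoxy-6-methylbenzoate | COC(=O)c1c(C)cc(OCc2ccccc2)cc1OC | intermediate
21 | 4-(benzyloxy)-2-methoxy-6-methylbenzoic acid | OC(=O)c1c(C)cc(OCc2ccccc2)cc1OC | intermediate
22 | 4-hydroxy-2-methoxy-6-methylbenzoic acid | OC(=O)c1c(C)cc(O)cc1OC | intermediate
23 | triisopropylsilyl 2-methoxy-6-methyl-4-(triisopropylsilyloxy)benzoate | CC(C)[Si](C(C)C)(C(C)C)OC(=O)c1c(C)cc(O[Si](C(C)C)(C(C)C)C(C)C)cc1OC | intermediate
24 | 2-methoxy-6-methyl-4-(triisopropylsilyloxy)benzoic acid | OC(=O)c1c(C)cc(O[Si](C(C)C)(C(C)C)C(C)C)cc1OC | intermediate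
25 | 2-methoxy-6-methyl-4-(triisopropylsilyloxy)benzoyl fluoride | FC(=O)c1c(C)cc(O[Si](C(C)C)(C(C)C)C(C)C)cc1OC | intermediate
26 | lithium 7-alkoxide of 17 | C/C=C/C1=CC2=C(CO1)C(=O)[C@](C)(O[Li])[C@H](O[Si](C)(C)C(C)(C)C)C2 | intermediate
27 | (6R,7R)-6-(tert-butyldimethylsilyloxy)-7-methyl-8-oxo-3-[(E)-prop-1-en-1-yl]-5,6,7,8-tetrahydro-1H-isochromen-7-yl 2-methoxy-6-methyl-4-(triisopropylsilyloxy)benzoate | C/C=C/C1=CC2=C(CO1)C(=O)[C@](C)(OC(=O)c1c(C)cc(O[Si](C(C)C)(C(C)C)C(C)C)cc1OC)[C@H](O[Si](C)(C)C(C)(C)C)C2 | intermediate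
28 | (6R,7R)-6-hydroxy-7-methyl-8-oxo-3-[(E)-prop-1-en-1-yl]-5,6,7,8-tetrahydro-1H-isochromen-7-yl 4-hydroxy-2-methoxy-6-methylbenzoate | C/C=C/C1=CC2=C(CO1)C(=O)[C@](C)(OC(=O)c1c(C)cc(O)cc1OC)[C@H](O)C2 | target

**Step count**
Total: 17 steps. Longest linear sequence: 11 steps (steps 1–9, 16 and 17, from (R)-carvone). The aroyl fluoride branch (steps 10–15) runs in parallel.

**Steps most likely to fail**

Step 16. The congested tertiary alkoxide may acylate too slowly. The silyl group may migrate from O6 to O7 so that acylation occurs at the wrong oxygen. The pyranone may also be deprotonated at C5 and decompose.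
Fallback: the ester is installed before the pyranone exists, where forcing conditions are tolerated. It sets out from diol 5 and returns at 27.
- TBSOTf and 2,6-lutidine at −78 °C should silylate the secondary hydroxyl of 5 to give (2R,3R,5R)-5-acetoxy-3-(tert-butyldimethylsilyloxy)-2-hydroxy-2-methylcyclohexan-1-one F6.
- DBU then eliminates acetic acid to give (5R,6R)-5-(tert-butyldimethylsilyloxy)-6-hydroxy-6-methylcyclohex-2-en-1-one F7.
- Deprotonation with LiN(SiMe3)2 and acylation with 25 in THF, warmed as far as rt if needed, should give the ester enone (1R,6R)-6-(tert-butyldimethylsilyloxy)-1-methyl-2-oxocyclohex-3-en-1-yl 2-methoxy-6-methyl-4-(triisopropylsilyloxy)benzoate F8.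
- The coupling of step 5 applied to F8 (the C6 silyl ether now steering the alkynyl group anti) should give the alkynol (1R,2R,4R,5R)-2-(tert-butyldimethylsilyloxy)-5-(hydroxymethyl)-1-methyl-6-oxo-4-[(E)-pent-3-en-1-yn-1-yl]cyclohexyl 2-methoxy-6-methyl-4-(triisopropylsilyloxy)benzoate F9.
- Ph3PAuNTf2 closes the pyran ring to the trans-fused hexahydroisochromenone ester F10, and DDQ as in step 7 gives 27.

Step 5. The aluminium enolate may be captured inefficiently by formaldehyde (protonation, formaldehyde oligomerisation, retro-aldol on work-up). 1,2-Addition or ethyl transfer may also compete.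
Fallback: the two bonds are formed in separate, individually known operations. It sets out from enone 7 (with lithium acetylide 10 made from 8 as in step 5) and returns at 13.
- 10 is transmetalated with ZnBr2 to bromo[(E)-pent-3-en-1-yn-1-yl]zinc F1.
- TBSOTf-promoted conjugate addition of F1 to 7 (THF–Et2O, −40 °C) should give the regiodefined tert-butyldimethylsilyl enol ether F2.
- Mukaiyama-type hydroxymethylation of F2 with aqueous formaldehyde and Yb(OTf)3 in THF should give 13.

Step 8. Hydration and ring-opening of the pyran enol ether may compete with acetal hydrolysis under acid.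
Fallback: the acetonide is removed before any enol ether is present. It sets out from alkynol 13 and returns at 17.
- Aqueous AcOH at 50 °C (or brief cold CF3CO2H–H2O) should give (2R,3R,5R,6R)-5,6-dihydroxy-2-(hydroxymethyl)-6-methyl-3-[(E)-pent-3-en-1-yn-1-yl]cyclohexan-1-one F3.
- Ph3PAuNTf2 should cyclise F3 through the primary hydroxyl only, because the C6 and C7 hydroxyls lie on the ring face opposite the alkyne. This gives (4aS,6R,7R,8aR)-6,7-dihydroxy-7-methyl-3-[(E)-prop-1-en-1-yl]-4a,5,6,7-tetrahydro-1H-isochromen-8(8aH)-one F4.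
- TBSOTf and 2,6-lutidine at −78 °C give the 6-O-tert-butyldimethylsilyl ether F5, and DDQ as in step 7 gives 17.

**Further compounds**
F1 | step 5 | bromo[(E)-pent-3-en-1-yn-1-yl]zinc | Br[Zn]C#C/C=C/C
F2 | step 5 | tert-butyldimethylsilyl C8=C8a enol ether of (3R,5R,6R)-5,6-(isopropylidenedioxy)-6-methyl-3-[(E)-pent-3-en-1-yn-1-yl]cyclohexan-1-one | CC(C)(C)[Si](C)(C)OC1=C[C@H](C#C/C=C/C)C[C@H]2OC(C)(C)O[C@@]12C
F3 | step 8 | (2R,3R,5R,6R)-5,6-dihydroxy-2-(hydroxymethyl)-6-methyl-3-[(E)-pent-3-en-1-yn-1-yl]cyclohexan-1-one | O=C1[C@](C)(O)[C@H](O)C[C@@H](C#C/C=C/C)[C@@H]1CO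
F4 | step 8 | (4aS,6R,7R,8aR)-6,7-dihydroxy-7-methyl-3-[(E)-prop-1-en-1-yl]-4a,5,6,7-tetrahydro-1H-isochromen-8(8aH)-one | C/C=C/C1=C[C@@H]2C[C@@H](O)[C@@](C)(O)C(=O)[C@H]2CO1
F5 | step 8 | (4aS,6R,7R,8aR)-6-(tert-butyldimethylsilyloxy)-7-hydroxy-7-methyl-3-[(E)-prop-1-en-1-yl]-4a,5,6,7-tetrahydro-1H-isochromen-8(8aH)-one | C/C=C/C1=C[C@@H]2C[C@@H](O[Si](C)(C)C(C)(C)C)[C@@](C)(O)C(=O)[C@H]2CO1
F6 | step 16 | (2R,3R,5R)-5-acetoxy-3-(tert-butyldimethylsilyloxy)-2-hydroxy-2-methylcyclohexan-1-one | O=C1[C@](C)(O)[C@H](O[Si](C)(C)C(C)(C)C)C[C@@H](OC(C)=O)C1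
F7 | step 16 | (5R,6R)-5-(tert-butyldimethylsilyloxy)-6-hydroxy-6-methylcyclohex-2-en-1-one | O=C1[C@](C)(O)[C@H](O[Si](C)(C)C(C)(C)C)CC=C1
F8 | step 16 | (1R,6R)-6-(tert-butyldimethylsilyloxy)-1-methyl-2-oxocyclohex-3-en-1-yl 2-methoxy-6-methyl-4-(triisopropylsilyloxy)benzoate | O=C1[C@](C)(OC(=O)c2c(C)cc(O[Si](C(C)C)(C(C)C)C(C)C)cc2OC)[C@H](O[Si](C)(C)C(C)(C)C)CC=C1
F9 | step 16 | (1R,2R,4R,5R)-2-(tert-butyldimethylsilyloxy)-5-(hydroxymethyl)-1-methyl-6-oxo-4-[(E)-pent-3-en-1-yn-1-yl]cyclohexyl 2-methoxy-6-methyl-4-(triisopropylsilyloxy)benzoate | O=C1[C@](C)(OC(=O)c2c(C)cc(O[Si](C(C)C)(C(C)C)C(C)C)cc2OC)[C@H](O[Si](C)(C)C(C)(C)C)C[C@@H](C#C/C=C/C)[C@@H]1CO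
F10 | step 16 | (4aS,6R,7R,8aR)-6-(tert-butyldimethylsilyloxy)-7-methyl-8-oxo-3-[(E)-prop-1-en-1-yl]-4a,5,6,7,8,8a-hexahydro-1H-isochromen-7-yl 2-methoxy-6-methyl-4-(triisopropylsilyloxy)benzoate | C/C=C/C1=C[C@@H]2C[C@@H](O[Si](C)(C)C(C)(C)C)[C@@](C)(OC(=O)c3c(C)cc(O[Si](C(C)C)(C(C)C)C(C)C)cc3OC)C(=O)[C@H]2CO1
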